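The slowness of these flasks shows in the target: by the last reading of the spring run it stands at 5.6 %, and free catalyst is charged in a smaller amount than starting material.

| flask | starting material | free catalyst | remark | time |
|---|---|---|---|---|
| spring | 2.4 M | 40 mM | run made earlier |  |
| dawn | 2.4 M | 90 mM | run made earlier |  |
| delta | 2.4 M | 60 mM |  | 2.5 min |
| theta | 2.4 M | 60 mM |  | 4.0 min |

| run | time / s | catalyst intermediate A / % | catalyst intermediate B / % | target / % | starting material / % |
|---|---|---|---|---|---|
| spring | 10.0 | 0.5 | 0.4 | 0 | 87.9 |
| spring | 15.0 | 0 | 0.5 | 0.9 | 83.8 |
| spring | 20.0 | 0.3 | 0 | 0 | 80.4 |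
| spring | 30.0 | 0.8 | 0 | 2.0 | 73.4 |
| spring | 50.0 | 0 | 0.4 | 1.8 | 63.2 |
| spring | 80.0 | 0.2 | 0.1 | 3.5 | 50.8 |
| spring | 120 | 0 | 0.2 | 5.6 | 40.4 |
| dawn | 15.0 | 0.2 | 1.2 | 1.2 | 79.6 |
| dawn | 30.0 | 0 | 0.1 | 2.6 | 70.4 |
| dawn | 50.0 | 0 | 0 | 4.4 | 59.0 |
| dawn | 60.0 | 0 | 0 | 5.8 | 55.3 |
| dawn | 80.0 | 0 | 1.1 | 7.7 | 47.1 |
| dawn | 90.0 | 0 | 0.3 | 8.7 | 44.6 |
| dawn | 120 | 0.2 | 0.3 | 12.9 | 34.9 |

(readings scatter by 0.5 percentage points)

- a reading of starting material is of its free form alone

- which of these there is most of at the end, counted by the starting material in it, delta (starting material / catalyst intermediate A / target / catalyst intermediate B)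
- which of these there is most of at the end, counted by the starting material in it, theta (starting material / catalyst intermediate A / target / catalyst intermediate B)
- final amount of the leader among these, as a percentage of the starting material charged, in delta
- final amount of the leader among these, as a percentage of the starting material charged, in theta

I write the balance of the catalyst: if it comes back after each turn, target made equals catalyst charged times turns per second times time. So I define the turn rate (the turnover frequency) as the target concentration made per catalyst charged per second, averaged from the start. The last readings of target, at 120 s, give 0.0280 /s in spring and 0.0287 /s in dawn, both resting on readings with a scatter of 0.5 percentage points. I carry their mean, the turn rate 0.0283 /s.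

Multiplying by catalyst and time and dividing by the charge, I reckon target at 10.6 % in delta, under the 34.9 % and 40.4 % of starting material at the last readings of dawn and spring, which lie 30.0 s before delta's end, so I name starting material as delta's leader. For theta I reckon 17.0 % of target, which is a weaker figure, as its time is twice that of the last readings.

The forecast names starting material in delta at 34.5 % and starting material in theta at 25 %, reasoning “so the catalyst is saturated”.

The flask gives starting material at 31.4 % in delta, and target at 24.5 % in theta, with starting material at 14.1 %.

    starting material + free catalyst ⇌ catalyst intermediate A (K = 20.0 /M, k = 0.930 /M/s)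
    catalyst intermediate A ⇌ catalyst intermediate B (K = 2.60, k = 7.60 /s)
    catalyst intermediate B → free catalyst + target (k = 0.730 /s)
    2 starting material → self-condensation product (k = 0.00220 /M/s)
    starting material + catalyst intermediate B ⇌ idle complex, settled at all times (K = 18.0 /M)

Delta's target, 11.4 %, stands above my 10.6 %, and theta's 24.5 % stands above my 17.0 %. The turn rate read from these results is 0.0303 /s in delta and 0.0408 /s in theta, against the carried 0.0283 /s. At its end, delta holds 84.3 % of the catalyst charged as idle complex, an off-cycle form, and theta holds 62.1 %. For the neighbour like delta with 0.10 M of free catalyst, the carried turn rate gives 17.7 % of target, and that flask gives 20.5 %.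

The numbers in the tables come from a simulation on assumed constants; the scatter is artificial.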